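The initiator charge is small, 5.00% of the free monomer charge, and the next run hangs on which charge to move: the transfer agent or the impurity.

free monomer 0.010 M (fed, over 25 s); transfer agent 3.00 mM; initiator 0.50 mM; impurity 0.23 mM; time 8.0 min; the fed solution adds 0.25 times the starting volume

- average number of monomer units in a chain (chains begun, living or dead) at 8.0 min
- part of the free monomer that has reacted at 8.0 min

- for a step with 2 of a species take k times the square, and two of it per event
- charges are per starting volume, the dose included; the dosed solution carries all of it
- the average divides the monomer in chains by the number of chains begun, living and dead together
- run time (flask): 8.0 min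

    free monomer + initiator → living end + monomer in chains (k1 = 17 M⁻¹ s⁻¹)
    free monomer + living end → monomer in chains + living end, rate k2*[living end]*[free monomer] (k2 = 6.3 M⁻¹ s⁻¹)
    living end + transfer agent → dead chain (k3 = 3.1 M⁻¹ s⁻¹)
    initiator + impurity → spent initiator A (k4 = 1800 M⁻¹ s⁻¹)
    2 initiator → spent initiator B (k5 = 160 M⁻¹ s⁻¹)
    initiator → spent initiator C (k6 = 8.4 × 10⁻⁴ s⁻¹)

At the charged amounts a living end adds free monomer at 0.0630 s⁻¹ and dies on transfer agent at 0.00930 s⁻¹, a pseudo-first-order death with half-life 1.2 min. Addition is the faster, and their ratio, the kinetic chain length, is 6.77. The added volume thins both charges alike, and the bit-by-bit feed makes no difference to the average. The chain-length number is one unit from the start plus that ratio times the fraction of free monomer left over the fraction of transfer agent left, 7.77 with both charges whole.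

Impurity does not enter this number. It takes initiator at 0.414 s⁻¹, faster than free monomer does at 0.170 s⁻¹, so it thins the chains begun. The reacted part is the number times the chains begun per free monomer charged, and with the whole initiator charge counted as chains begun that product is 38.9%. By this product the transfer agent bears on the reacted part as well as on the length, and the impurity bears on it through the chains begun.

This reckoning stops at 7.77 and that product. The forecast, lower on both, says 7.3 and 8.8%, on the ground that “that short life limits propagation to a few monomers per chain”.

The flask gives 7.15 and 8.63%, and the forecast held. At 8.00 min living ends are still 3.45% of the chains begun in this flask. With 91% of the free monomer and 96% of the transfer agent left, the number reads 7.42, and this flask left until 80.0 min gives 7.37.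

The neighbour flask holds a quarter of the impurity. Its fractions left, 87% and 94%, give the number 7.27. Computed, that neighbour flask gives 7.05 and 12.7% reacted.

(The rate constants belong to no real substance; what happens was integrated by code.)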